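**Plan**

1. Numbering used throughout: C1 ketone, C2 bridgehead CH, C3=C4 alkene bridge (methyl on C4), C5 quaternary bridgehead, C6 lactone O–CH, C7–C9 rest of ring B, C10 quaternary C–CH3, C11/C12 lactone α-carbon and carbonyl, C1′H2–C2′H saturated bridge, C3′ the alkene carbon on C2′.
2. Enabling feature: the C6 oxygen and the C12 carbonyl are 1,4-related through C7 and C11, and C6 sits on the quaternary bridgehead C5, which has no α-hydrogen. A formyl group on C5 can therefore act as an acyl anion towards C7 of an (E)-2-methylenoate tethered to C10 and close ring B at C6–C7.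
3. Retrosynthetic cuts: lactone O–C12 and the C6 carbinol (from a C6 ketone), C6–C7 (Stetter), C7=C11 (Wittig), C9–C10 (enolate allylation), C2–C3 and C4–C5 (Michael–Michael annulation with methyl acrylate, whose ester carbon ends as the C4 methyl), C5–C6 (hydroxymethyl anion plus 1,3-carbonyl transposition), and the CH2–CH2 bond of the side chain (sulfone coupling), back to (R)-carvone.
4. Forward order: side chain and the C6 carbon are attached to the carvone ring (C1, C2, C2′, C1′, C5, C10), then the C3–C4 bridge gives the bicyclo[2.2.2]octane, then ring B, then the γ-lactone.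
5. Stereochemistry: C2′ comes from (R)-carvone; C2 and C5 from annulation anti to the C2′ substituent; C10 from allylation anti to the endo ester on C4; C7 (equatorial) and C11 from syn acyl/H addition to the (E)-enoate, with C7 also under thermodynamic control; C6 from equatorial hydride attack.

Key step: step 17

Remark: PMB is 4-methoxybenzyl; the 1,3-carbonyl transposition of step 7 is what makes natural (R)-carvone the correct antipode, since the enone that enters the annulation is then the (S)-3-substituted carvone.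

**Step 1**
Reactants: 1 tributyl(iodomethyl)stannane; 2 4-methoxybenzyl alcohol
Product: 3 tributyl{[(4-methoxybenzyl)oxy]methyl}stannane
Conditions: NaH, THF/DMF, 0 °C → rt
Reagents that add atoms: none
Why: Williamson ether synthesis, the alkoxide of 2 displacing iodide from the primary α-stannyl carbon, gives a storable precursor of a protected hydroxymethyl anion.

**Step 2**
Reactants: 4 1-bromo-3-methylbut-2-ene; 5 sodium benzenesulfinate
Product: 6 (3-methylbut-2-en-1-yl) phenyl sulfone
Conditions: DMF, rt
Reagents that add atoms: none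
Why: SN2 S-alkylation of the sulfinate by the primary allylic bromide gives the sulfone that serves as a prenyl anion equivalent.

**Step 3**
Reactants: 7 (R)-carvone
Product: 8 (5R)-5-(3-chloroprop-1-en-2-yl)-2-methylcyclohex-2-en-1-one
Conditions: Ca(OCl)2, solid CO2, CH2Cl2/H2O, 0 °C
Reagents that add atoms: calcium hypochlorite, [Ca+2].[O-]Cl.[O-]Cl
Why: Ene-type allylic chlorination by HOCl should take place at the electron-rich 1,1-disubstituted alkene, the conjugated ring alkene being deactivated; the stereocentre is not involved.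

**Step 4**
Reactants: 3 tributyl{[(4-methoxybenzyl)oxy]methyl}stannane; 8 (5R)-5-(3-chloroprop-1-en-2-yl)-2-methylcyclohex-2-en-1-one
Product: 10 (5R)-5-(3-chloroprop-1-en-2-yl)-1-{[(4-methoxybenzyl)oxy]methyl}-2-methylcyclohex-2-en-1-ol, via alkoxymethyllithium 9 (not isolated)
Conditions: n-BuLi, THF, −78 °C; then 8, −78 °C; H2O
Reagents that add atoms: none
Why: Tin–lithium exchange gives the α-alkoxymethyllithium, which should add 1,2 to the enone carbonyl at −78 °C faster than it displaces the allylic chloride; the new carbinol centre is erased in step 7, so both epimers serve.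

**Step 5**
Reactants: 6 (3-methylbut-2-en-1-yl) phenyl sulfone; 10 (5R)-5-(3-chloroprop-1-en-2-yl)-1-{[(4-methoxybenzyl)oxy]methyl}-2-methylcyclohex-2-en-1-ol
Product: 12 (5R)-1-{[(4-methoxybenzyl)oxy]methyl}-2-methyl-5-[6-methyl-4-(phenylsulfonyl)hepta-1,5-dien-2-yl]cyclohex-2-en-1-ol, via lithiated sulfone 11 (not isolated)
Conditions: n-BuLi, THF, −78 °C; then 10, DMPU, −78 → −20 °C
Reagents that add atoms: none
Why: Julia-type sulfone alkylation: the allylic α-sulfonyl carbanion reacts at its α-carbon with the 2-substituted allylic chloride (SN2 and SN2′ give the same product); the sulfonyl carbon is a transient stereocentre.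

**Step 6**
Reactants: 12 (5R)-1-{[(4-methoxybenzyl)oxy]methyl}-2-methyl-5-[6-methyl-4-(phenylsulfonyl)hepta-1,5-dien-2-yl]cyclohex-2-en-1-ol
Product: 13 (5R)-1-{[(4-methoxybenzyl)oxy]methyl}-2-methyl-5-(6-methylhepta-1,5-dien-2-yl)cyclohex-2-en-1-ol
Conditions: PdCl2[Ph2P(CH2)3PPh2] (5 mol %), LiBHEt3, THF, 0 °C
Reagents that add atoms: none
Why: Palladium-catalysed reductive desulfonylation: zerovalent palladium ionises the allylic sulfone to a π-allyl complex and hydride should attack its less substituted terminus, so the trisubstituted alkene stays in place.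

**Step 7**
Reactants: 13 (5R)-1-{[(4-methoxybenzyl)oxy]methyl}-2-methyl-5-(6-methylhepta-1,5-dien-2-yl)cyclohex-2-en-1-ol
Product: 14 (5S)-3-{[(4-methoxybenzyl)oxy]methyl}-2-methyl-5-(6-methylhepta-1,5-dien-2-yl)cyclohex-2-en-1-one
Conditions: [C5H5NH][CrO3Cl] (pyridinium chlorochromate), Celite, CH2Cl2, rt
Reagents that add atoms: pyridinium chlorochromate, [O-][Cr](=O)(=O)Cl.c1cc[nH+]cc1
Why: Dauben oxidative 1,3-transposition: the tertiary allylic chromate ester undergoes a [3,3] shift and the secondary chromate is oxidised to the enone, which moves the carbonyl to the other side of the carvone stereocentre and puts the protected C6 carbon on the future C5.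

**Step 8**
Reactants: 14 (5S)-3-{[(4-methoxybenzyl)oxy]methyl}-2-methyl-5-(6-methylhepta-1,5-dien-2-yl)cyclohex-2-en-1-one; 15 methyl acrylate; 16 allyl iodide
Product: 19 C10-allyl bicyclo[2.2.2]octanone ester, via lithium dienolate 17 (not isolated), via bicyclic lithium enolate 18 (not isolated)
Conditions: LiN(SiMe3)2, THF, −78 °C; 15, −78 °C → rt; then DMPU, 16, −40 °C → rt
Reagents that add atoms: none
Why: Michael–Michael annulation then enolate alkylation: the kinetic α′-dienolate adds to methyl acrylate anti to the C2′ substituent and the ester enolate closes onto C5 (ester endo, lithium-chelated), setting C2, C5 and C4; the regiodefined C1–C10 enolate is then allylated anti to the endo ester, on the side of the C1′–C2′ bridge, setting C10.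

**Step 9**
Reactants: 19 C10-allyl bicyclo[2.2.2]octanone ester
Product: 23 bicyclic C3=C4 enoate, via ester lithium enolate 20 (not isolated), via phenylselanyl ester 21 (not isolated), via selenoxide 22 (not isolated)
Conditions: LiN(iPr)2, THF, −78 °C; PhSeBr, −78 °C; then H2O2 (30 % aq.), pyridine, CH2Cl2, 0 °C → rt
Reagents that add atoms: none
Why: Selenoxide route to an enoate: only the ester can be enolised because the C1 ketone cannot (C10 quaternary, C2 bridgehead), and the selenoxide can only eliminate syn towards C3 since C5 is quaternary.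

**Step 10**
Reactants: 23 bicyclic C3=C4 enoate
Product: 24 allylic alcohol diol (C4–CH2OH and C1–OH)
Conditions: i-Bu2AlH, CH2Cl2, −78 → 0 °C; aq. KNaC4H4O6
Reagents that add atoms: none
Why: Hydride 1,2-reduction of the unsaturated ester gives the allylic alcohol carrying the future C4 methyl carbon; the C1 ketone is reduced at the same time (either epimer serves, it is reoxidised in step 12).

**Step 11**
Reactants: 24 allylic alcohol diol (C4–CH2OH and C1–OH)
Product: 26 C4-methyl alkene alcohol, via allylic mesylate 25 (not isolated)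
Conditions: MsCl, Et3N, CH2Cl2, −40 °C; then LiBHEt3, THF, 0 °C
Reagents that add atoms: none
Why: Selective sulfonylation of the primary allylic alcohol over the shielded secondary C1 alcohol, then SN2 hydride displacement, should turn CH2OH into the C4 methyl without moving the C3=C4 double bond.

**Step 12**
Reactants: 26 C4-methyl alkene alcohol
Product: 27 C10-allyl bicyclo[2.2.2]octenone
Conditions: Dess–Martin periodinane, NaHCO3, CH2Cl2, rt
Reagents that add atoms: none
Why: Dess–Martin oxidation returns the C1 ketone under neutral conditions that leave the PMB ether and the alkenes untouched.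

**Step 13**
Reactants: 27 C10-allyl bicyclo[2.2.2]octenone
Product: 28 C7 aldehyde
Conditions: PdCl2(PhCN)2 (10 mol %), CuCl2·2H2O (10 mol %), AgNO2 (5 mol %), O2 (1 atm), t-BuOH/MeNO2, rt
Reagents that add atoms: dioxygen, O=O
Why: Nitrite-modified, aldehyde-selective Wacker oxidation: the monosubstituted allyl terminus is expected to be the only alkene that undergoes oxypalladation, with anti-Markovnikov delivery of oxygen.

**Step 14**
Reactants: 28 C7 aldehyde; 29 methyl 2-(triphenylphosphoranylidene)propanoate
Product: 30 (E)-2-methylenoate PMB ether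
Conditions: CH2Cl2, 40 °C
Reagents that add atoms: none
Why: Wittig olefination with the stabilised α-methyl ylide should give the (E)-trisubstituted enoate; the hindered C1 ketone does not compete.

**Step 15**
Reactants: 30 (E)-2-methylenoate PMB ether
Product: 31 C6 primary alcohol
Conditions: DDQ, CH2Cl2/pH 7 phosphate buffer, 0 °C
Reagents that add atoms: none
Why: Oxidative PMB ether cleavage (hydride abstraction at the electron-rich benzylic position, then hydrolysis) frees the C6 alcohol without touching the isolated alkenes or the enoate.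

**Step 16**
Reactants: 31 C6 primary alcohol
Product: 32 C5-formyl bicyclo[2.2.2]octenone with the (E)-enoate chain on C10
Conditions: Dess–Martin periodinane, NaHCO3, CH2Cl2, rt
Reagents that add atoms: none
Why: Dess–Martin oxidation of the neopentyl primary alcohol gives the bridgehead aldehyde, which can neither enolise nor epimerise.

**Step 17**
Reactants: 32 C5-formyl bicyclo[2.2.2]octenone with the (E)-enoate chain on C10
Product: 33 tricyclic C1,C6-diketo ester
Conditions: 2-(pentafluorophenyl)-6,7-dihydro-5H-pyrrolo[2,1-c][1,2,4]triazol-2-ium tetrafluoroborate (20 mol %), KN(SiMe3)2 (20 mol %), toluene, rt → 60 °C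
Reagents that add atoms: none
Why: The triazolylidene adds to the C6 aldehyde, proton transfer gives the enaminol (acyl anion equivalent), this adds to C7 of the enoate, and protonation at C11 with loss of the carbene gives the γ-keto ester; the closest known type is the intramolecular Stetter reaction of aliphatic aldehydes with α,β-disubstituted acceptors. Ring B closes 6-exo-trig, helped by the two reacting arms sitting on adjacent quaternary carbons (C5 and C10) of a rigid bicycle. C7 should be set by a chair-like closure that leaves the C11 branch equatorial, and because C7 ends up α to the new ketone it can also relax to that epimer under the basic conditions. C11 should be set by proton delivery from the enaminol oxygen to the face on which the C–C bond formed, so that syn addition across the (E)-alkene gives the C7/C11 relationship of the target. The step needs conjugate addition to win over aldol and benzoin paths: C5 has no α-hydrogen, the C1 ketone cannot be enolised, and a cross-benzoin onto C1 would need a four-membered ring.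

**Step 18**
Reactants: 33 tricyclic C1,C6-diketo ester
Product: 35 C1-hydroxy lactone, via dihydroxy ester 34 (not isolated)
Conditions: KBH(sec-Bu)3, THF, −78 → −20 °C; H2O
Reagents that add atoms: none
Why: Bulky-hydride reduction: attack on the C6 ketone from the equatorial side of ring B, away from the axial C10 methyl, should give the axial alkoxide, which is cis to the C7 side chain and closes the γ-lactone by acyl substitution; the more exposed C1 ketone is expected to be reduced as well and is restored in step 19.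

**Step 19**
Reactants: 35 C1-hydroxy lactone
Product: 36 CNP0385704.2
Conditions: Dess–Martin periodinane, NaHCO3, CH2Cl2, rt
Reagents that add atoms: none
Why: Dess–Martin oxidation of the one remaining alcohol gives the C1 ketone without exposing the lactone or the centres α to carbonyl groups to base.

**Compound list**

1 | tributyl(iodomethyl)stannane | CCCC[Sn](CCCC)(CCCC)CI | starting material
2 | 4-methoxybenzyl alcohol | COc1ccc(CO)cc1 | starting material
3 | tributyl{[(4-methoxybenzyl)oxy]methyl}stannane | CCCC[Sn](CCCC)(CCCC)COCc1ccc(OC)cc1 | intermediate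
4 | 1-bromo-3-methylbut-2-ene | CC(C)=CCBr | starting material
5 | sodium benzenesulfinate | [Na+].[O-]S(=O)c1ccccc1 | starting material
6 | (3-methylbut-2-en-1-yl) phenyl sulfone | CC(C)=CCS(=O)(=O)c1ccccc1 | intermediate
7 | (R)-carvone | CC1=CC[C@H](CC1=O)C(C)=C | starting material
8 | (5R)-5-(3-chloroprop-1-en-2-yl)-2-methylcyclohex-2-en-1-one | C=C(CCl)[C@@H]1CC=C(C)C(=O)C1 | intermediate
9 | {[(4-methoxybenzyl)oxy]methyl}lithium | [Li]COCc1ccc(OC)cc1 | intermediate
10 | (5R)-5-(3-chloroprop-1-en-2-yl)-1-{[(4-methoxybenzyl)oxy]methyl}-2-methylcyclohex-2-en-1-ol (both C1 epimers) | C=C(CCl)[C@@H]1CC=C(C)C(O)(COCc2ccc(OC)cc2)C1 | intermediate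
11 | [3-methyl-1-(phenylsulfonyl)but-2-en-1-yl]lithium | [Li]C(C=C(C)C)S(=O)(=O)c1ccccc1 | intermediate
12 | (5R)-1-{[(4-methoxybenzyl)oxy]methyl}-2-methyl-5-[6-methyl-4-(phenylsulfonyl)hepta-1,5-dien-2-yl]cyclohex-2-en-1-ol (epimers at C1 and at the sulfonyl carbon) | C=C(CC(C=C(C)C)S(=O)(=O)c1ccccc1)[C@@H]1CC=C(C)C(O)(COCc2ccc(OC)cc2)C1 | intermediate
13 | (5R)-1-{[(4-methoxybenzyl)oxy]methyl}-2-methyl-5-(6-methylhepta-1,5-dien-2-yl)cyclohex-2-en-1-ol (both C1 epimers) | C=C(CCC=C(C)C)[C@@H]1CC=C(C)C(O)(COCc2ccc(OC)cc2)C1 | intermediate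
14 | (5S)-3-{[(4-methoxybenzyl)oxy]methyl}-2-methyl-5-(6-methylhepta-1,5-dien-2-yl)cyclohex-2-en-1-one | C=C(CCC=C(C)C)[C@H]1CC(COCc2ccc(OC)cc2)=C(C)C(=O)C1 | intermediate
15 | methyl acrylate | C=CC(=O)OC | starting material
16 | allyl iodide | C=CCI | starting material
17 | kinetic (cross-conjugated) lithium dienolate of 14 | C=C(CCC=C(C)C)[C@H]1CC(COCc2ccc(OC)cc2)=C(C)C(O[Li])=C1 | intermediate
18 | bicyclic lithium enolate (C1–OLi, C1=C10; endo CO2Me on C4; CH2OPMB on C5) | C=C(CCC=C(C)C)[C@H]1C[C@]2(COCc3ccc(OC)cc3)[C@@H](C(=O)OC)C[C@H]1C(O[Li])=C2C | intermediate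
19 | methyl 6-allyl-1-{[(4-methoxybenzyl)oxy]methyl}-6-methyl-8-(6-methylhepta-1,5-dien-2-yl)-5-oxobicyclo[2.2.2]octane-2-carboxylate (C2, C5, C10, C2′ as in the target; allyl on the side of the C1′–C2′ bridge; ester on C4 towards the ketone bridge) | C=C(CCC=C(C)C)[C@H]1C[C@]2(COCc3ccc(OC)cc3)[C@@H](C(=O)OC)C[C@H]1C(=O)[C@]2(C)CC=C | intermediate
20 | lithium ester enolate of 19 (C4=C(OMe)OLi) | C=C(CCC=C(C)C)[C@H]1C[C@]2(COCc3ccc(OC)cc3)C(=C(OC)O[Li])C[C@H]1C(=O)[C@]2(C)CC=C | intermediate
21 | C4-phenylselanyl ester | C=C(CCC=C(C)C)[C@H]1C[C@]2(COCc3ccc(OC)cc3)C([Se]c3ccccc3)(C(=O)OC)C[C@H]1C(=O)[C@]2(C)CC=C | intermediate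
22 | C4-phenylseleninyl ester (selenoxide) | C=C(CCC=C(C)C)[C@H]1C[C@]2(COCc3ccc(OC)cc3)C([Se](=O)c3ccccc3)(C(=O)OC)C[C@H]1C(=O)[C@]2(C)CC=C | intermediate
23 | methyl 6-allyl-1-{[(4-methoxybenzyl)oxy]methyl}-6-methyl-8-(6-methylhepta-1,5-dien-2-yl)-5-oxobicyclo[2.2.2]oct-2-ene-2-carboxylate | C=C(CCC=C(C)C)[C@H]1C[C@]2(COCc3ccc(OC)cc3)C(C(=O)OC)=C[C@H]1C(=O)[C@]2(C)CC=C | intermediate
24 | 6-allyl-2-(hydroxymethyl)-1-{[(4-methoxybenzyl)oxy]methyl}-6-methyl-8-(6-methylhepta-1,5-dien-2-yl)bicyclo[2.2.2]oct-2-en-5-ol (both C1 epimers) | C=C(CCC=C(C)C)[C@H]1C[C@]2(COCc3ccc(OC)cc3)C(CO)=C[C@H]1C(O)[C@]2(C)CC=C | intermediate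
25 | primary allylic methanesulfonate of 24 | C=C(CCC=C(C)C)[C@H]1C[C@]2(COCc3ccc(OC)cc3)C(COS(C)(=O)=O)=C[C@H]1C(O)[C@]2(C)CC=C | intermediate
26 | 6-allyl-1-{[(4-methoxybenzyl)oxy]methyl}-2,6-dimethyl-8-(6-methylhepta-1,5-dien-2-yl)bicyclo[2.2.2]oct-2-en-5-ol (both C1 epimers) | C=C(CCC=C(C)C)[C@H]1C[C@]2(COCc3ccc(OC)cc3)C(C)=C[C@H]1C(O)[C@]2(C)CC=C | intermediate
27 | 6-allyl-1-{[(4-methoxybenzyl)oxy]methyl}-2,6-dimethyl-8-(6-methylhepta-1,5-dien-2-yl)bicyclo[2.2.2]oct-2-en-5-one | C=C(CCC=C(C)C)[C@H]1C[C@]2(COCc3ccc(OC)cc3)C(C)=C[C@H]1C(=O)[C@]2(C)CC=C | intermediate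
28 | 3-[1-{[(4-methoxybenzyl)oxy]methyl}-2,6-dimethyl-8-(6-methylhepta-1,5-dien-2-yl)-5-oxobicyclo[2.2.2]oct-2-en-6-yl]propanal | C=C(CCC=C(C)C)[C@H]1C[C@]2(COCc3ccc(OC)cc3)C(C)=C[C@H]1C(=O)[C@]2(C)CCC=O | intermediate
29 | methyl 2-(triphenylphosphoranylidene)propanoate | COC(=O)C(C)=P(c1ccccc1)(c1ccccc1)c1ccccc1 | starting material
30 | methyl (2E)-5-[1-{[(4-methoxybenzyl)oxy]methyl}-2,6-dimethyl-8-(6-methylhepta-1,5-dien-2-yl)-5-oxobicyclo[2.2.2]oct-2-en-6-yl]-2-methylpent-2-enoate | C=C(CCC=C(C)C)[C@H]1C[C@]2(COCc3ccc(OC)cc3)C(C)=C[C@H]1C(=O)[C@]2(C)CC/C=C(\C)C(=O)OC | intermediate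
31 | C5-hydroxymethyl analogue of 30 | C=C(CCC=C(C)C)[C@H]1C[C@]2(CO)C(C)=C[C@H]1C(=O)[C@]2(C)CC/C=C(\C)C(=O)OC | intermediate
32 | C5-formyl bicyclo[2.2.2]octenone with the (E)-enoate chain on C10 | C=C(CCC=C(C)C)[C@H]1C[C@]2(C=O)C(C)=C[C@H]1C(=O)[C@]2(C)CC/C=C(\C)C(=O)OC | intermediate
33 | tricyclic C1,C6-diketone with the methyl propanoate branch equatorial on C7 | C=C(CCC=C(C)C)[C@H]1C[C@]23C(C)=C[C@H]1C(=O)[C@]2(C)CC[C@@H]([C@H](C)C(=O)OC)C3=O | intermediate
34 | C1,C6-dihydroxy ester (C6–OH axial on ring B; C1 epimers) | C=C(CCC=C(C)C)[C@H]1C[C@]23C(C)=C[C@H]1C(O)[C@]2(C)CC[C@@H]([C@H](C)C(=O)OC)[C@H]3O | intermediate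
35 | C1-hydroxy cis-fused γ-lactone (C1 epimers) | C=C(CCC=C(C)C)[C@H]1C[C@]23C(C)=C[C@H]1C(O)[C@]2(C)CC[C@H]1[C@H](C)C(=O)O[C@H]13 | intermediate
36 | CNP0385704.2 | C=C(CCC=C(C)C)[C@H]1C[C@]23C(C)=C[C@H]1C(=O)[C@]2(C)CC[C@H]1[C@H](C)C(=O)O[C@H]13 | target

**Step count and risks**

Total step count: 19 (steps 1 and 2 make reagents off the main line).
Longest linear sequence: 17 steps (steps 3 to 19, from (R)-carvone).

The three steps most likely to fail:

1. Step 17. The carbene may add too slowly to the crowded bridgehead aldehyde, or the enaminol may fail to add to the weakly electrophilic trisubstituted enoate, so that nothing turns over; protonation at C11 may also be unselective. The fallback sets out from 32 and comes back at 33. The aldehyde would be oxidised (NaClO2, NaH2PO4, 2-methylbut-2-ene, t-BuOH/H2O) to the bridgehead carboxylic acid F1 and converted (PhSeSePh, PBu3, CH2Cl2) into the Se-phenyl selenoester F2. The acyl radical released from F2 ((Me3Si)3SiH, Et3B/air, benzene, rt, under CO to hold back decarbonylation) would add 6-exo-trig to C7, and hydrogen-atom transfer to C11 would give 33. If C11 came out mixed, it would be equilibrated at the lactone stage (catalytic DBU on 35) to the epimer with the methyl on the convex face, which is the one the target has.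

2. Step 8. Closure of the ester enolate onto the fully substituted C5 may stall at the mono-Michael stage, and allylation of the crowded C1–C10 enolate may be slow, go to oxygen or lose facial control. The fallback sets out from 14 and comes back at 19. The kinetic trimethylsilyl dienol ether F3 (LiN(iPr)2, Me3SiCl, THF, −78 °C) would be heated with methyl acrylate (toluene, 110 °C) in a neutral Diels–Alder reaction to the endo adduct, the bicyclic silyl enol ether F4. Its enolate would then be released without strong base ([(Me2N)3S][Me3SiF2], THF, −78 °C → rt) in the presence of allyl iodide to give 19.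

3. Step 13. Oxypalladation may turn to the Markovnikov sense (methyl ketone), or a palladium hydride may move the terminal double bond before oxidation. The fallback sets out from 27 and comes back at 28. Rhodium-catalysed hydroboration (catecholborane, RhCl(PPh3)3, THF, 0 °C), which picks the monosubstituted alkene and outpaces ketone reduction, would give the catechol boronate F5. Oxidation in the same flask (NaBO3·4H2O) would give the primary alcohol F6, and Dess–Martin oxidation of F6 the aldehyde 28.

**Further compounds**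

F1 | step 17 | bridgehead carboxylic acid (CO2H on C5 in place of the CHO of 32) | C=C(CCC=C(C)C)[C@H]1C[C@]2(C(=O)O)C(C)=C[C@H]1C(=O)[C@]2(C)CC/C=C(\C)C(=O)OC
F2 | step 17 | Se-phenyl selenoester of F1 | C=C(CCC=C(C)C)[C@H]1C[C@]2(C(=O)[Se]c3ccccc3)C(C)=C[C@H]1C(=O)[C@]2(C)CC/C=C(\C)C(=O)OC
F3 | step 8 | kinetic trimethylsilyl dienol ether of 14 | C=C(CCC=C(C)C)[C@H]1CC(COCc2ccc(OC)cc2)=C(C)C(O[Si](C)(C)C)=C1
F4 | step 8 | bicyclic trimethylsilyl enol ether (C1–OSiMe3, C1=C10; endo CO2Me on C4) | C=C(CCC=C(C)C)[C@H]1C[C@]2(COCc3ccc(OC)cc3)[C@@H](C(=O)OC)C[C@H]1C(O[Si](C)(C)C)=C2C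
F5 | step 13 | catechol boronate (C10–CH2CH2CH2–B) from 27 | C=C(CCC=C(C)C)[C@H]1C[C@]2(COCc3ccc(OC)cc3)C(C)=C[C@H]1C(=O)[C@]2(C)CCCB1Oc2ccccc2O1
F6 | step 13 | primary alcohol (C10–CH2CH2CH2OH) from 27 | C=C(CCC=C(C)C)[C@H]1C[C@]2(COCc3ccc(OC)cc3)C(C)=C[C@H]1C(=O)[C@]2(C)CCCO
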